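## Retrosynthetic overview

- Last bond: C6–prenyl, made by Friedel–Crafts C-prenylation of 3,5,7,8-tetrahydroxyflavone, whose C6 is the only free, OH-activated ring carbon.
- Before that: global O-demethylation of 3-hydroxy-5,7,8-trimethoxyflavone, so the methyl ethers are gone before the acid-sensitive prenyl group arrives.
- The pyranone C ring is the only ring formed, by Algar–Flynn–Oyamada oxidative cyclisation of a 2'-hydroxychalcone; the A and B rings are bought as benzenes.
- Chalcone: Claisen–Schmidt condensation of benzaldehyde with 2-hydroxy-3,4,6-trimethoxyacetophenone.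
- Acetophenone: Friedel–Crafts acetylation of 1,2,3,5-tetramethoxybenzene with in-flask cleavage of the flanked ortho-OMe, which fixes the 5,7,8 (not 5,6,7) oxygen pattern.

Assumption: platanetin has no stereocentre and no stereogenic double bond, so "single enantiomer" needs no stereocontrol, and 1,2,3,5-tetramethoxybenzene is taken as a catalogue chemical.

## Route

Step 1
Reactants: 1 1,2,3,5-tetramethoxybenzene
Product: 3 2-hydroxy-3,4,6-trimethoxyacetophenone, via 2,3,4,6-tetramethoxyacetophenone 2 (not isolated)
Conditions: AcCl (1.2 equiv), AlCl3 (2.5 equiv), Et2O, 0 °C → rt, 24 h; then ice/2 M HCl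
Reagents that add atoms: acetyl chloride, CC(=O)Cl
Why: Friedel–Crafts acylation at one of the two equivalent free positions, after which the AlCl3-chelated ketone cleaves the ortho-OMe that is squeezed between the acetyl and a neighbouring OMe, leaving the chelated 2-OH that later becomes O1.

Step 2
Reactants: 3 2-hydroxy-3,4,6-trimethoxyacetophenone; 4 benzaldehyde
Product: 6 (E)-2'-hydroxy-3',4',6'-trimethoxychalcone, via racemic aldol adduct 5 (not isolated)
Conditions: KOH (50% aq.), EtOH, rt, 24–48 h; then HCl to pH 3
Reagents that add atoms: none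
Why: Claisen–Schmidt condensation, in which the non-enolisable aldehyde takes the acetophenone enolate and E1cB dehydration gives the thermodynamically favoured E-enone.

Step 3
Reactants: 6 (E)-2'-hydroxy-3',4',6'-trimethoxychalcone
Product: 8 3-hydroxy-5,7,8-trimethoxyflavone, via racemic trans-dihydroflavonol 7 (not isolated)
Conditions: 30% H2O2, 2 M NaOH, MeOH, 0 °C → rt, 16 h; then HCl
Reagents that add atoms: hydrogen peroxide, OO
Why: Algar–Flynn–Oyamada reaction, in which the phenoxide closes onto the β-carbon while the α-carbon is hydroxylated by H2O2 and the resulting dihydroflavonol is oxidised in the flask to the flavonol, erasing both transient stereocentres.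

Step 4
Reactants: 8 3-hydroxy-5,7,8-trimethoxyflavone
Product: 9 3,5,7,8-tetrahydroxyflavone
Conditions: BBr3 (7 equiv), CH2Cl2, −78 °C → rt, 16 h, Ar; then ice-water
Reagents that add atoms: none
Why: BBr3 Lewis-acid O-demethylation (bromide SN2 at each boron-activated methyl ether) under anhydrous, low-temperature conditions that avoid Wessely–Moser isomerisation, on a core that carries no acid-sensitive group yet.

Step 5
Reactants: 9 3,5,7,8-tetrahydroxyflavone
Product: 10 platanetin (3,5,7,8-tetrahydroxy-6-(3-methylbut-2-enyl)flavone)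
Conditions: 2-methylbut-3-en-2-ol (1.5 equiv, slow addition), BF3·OEt2 (0.5 equiv), dioxane, rt, 3–6 h, Ar; then H2O/MeOH; unreacted 9 recycled
Reagents that add atoms: 2-methylbut-3-en-2-ol, CC(C)(O)C=C
Why: Friedel–Crafts C-prenylation, in which the dimethylallyl cation attacks through its primary terminus at C6 (the only unsubstituted A-ring carbon, ortho to 5-OH and 7-OH and para to O1) while O-prenyl ethers revert under the Lewis acid, and no stereocentre is created.

## Compound list

1 | 1,2,3,5-tetramethoxybenzene | COc1cc(OC)c(OC)c(OC)c1 | starting material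
2 | 2,3,4,6-tetramethoxyacetophenone (not isolated) | CC(=O)c1c(OC)cc(OC)c(OC)c1OC | intermediate
3 | 2-hydroxy-3,4,6-trimethoxyacetophenone | CC(=O)c1c(OC)cc(OC)c(OC)c1O | intermediate
4 | benzaldehyde | O=Cc1ccccc1 | starting material
5 | 3-hydroxy-1-(2-hydroxy-3,4,6-trimethoxyphenyl)-3-phenylpropan-1-one, racemic aldol adduct (not isolated) | COc1cc(OC)c(C(=O)CC(O)c2ccccc2)c(O)c1OC | intermediate
6 | (E)-2'-hydroxy-3',4',6'-trimethoxychalcone | COc1cc(OC)c(C(=O)/C=C/c2ccccc2)c(O)c1OC | intermediate
7 | trans-3-hydroxy-5,7,8-trimethoxyflavanone, racemic, (2R,3R) enantiomer drawn (not isolated) | c1ccccc1[C@@H]2[C@@H](O)C(=O)c3c(OC)cc(OC)c(OC)c3O2 | intermediate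
8 | 3-hydroxy-5,7,8-trimethoxyflavone | COc1cc(OC)c2c(=O)c(O)c(-c3ccccc3)oc2c1OC | intermediate
9 | 3,5,7,8-tetrahydroxyflavone | O=c1c(O)c(-c2ccccc2)oc2c(O)c(O)cc(O)c12 | intermediate
10 | platanetin | CC(C)=CCc1c(O)c(O)c2oc(-c3ccccc3)c(O)c(=O)c2c1O | target

## Count and risks

Total step count: 5. Longest linear sequence: 5 steps (1 → 3 → 6 → 8 → 9 → 10).

**Step 5, direct C-prenylation.** This is the most likely step to fail: the expected yield is modest, the product can cyclise onto the 5-OH or 7-OH to give a dimethylchroman, and 9 is air-sensitive. The fallback sets out from 9 and comes back at 10, replacing the cationic alkylation with a [3,3] route. Peracetylation (Ac2O, pyridine, DMAP) gives 3,5,7,8-tetraacetoxyflavone F1. PhSH/imidazole in NMP at 0 °C removes only the 7-acetate, the most activated aryl ester (para to the pyranone carbonyl), giving 3,5,8-triacetoxy-7-hydroxyflavone F2. Pd(PPh3)4-catalysed decarboxylative O-alkylation with tert-butyl 2-methylbut-3-en-2-yl carbonate in THF gives 3,5,8-triacetoxy-7-(2-methylbut-3-en-2-yloxy)flavone F3. Aromatic Claisen rearrangement in toluene at 110 °C delivers the allyl unit with inversion to C6, since C8 is blocked, giving 3,5,8-triacetoxy-7-hydroxy-6-prenylflavone F4. Degassed K2CO3/MeOH at 0 °C → rt, followed by mild acidification, gives 10 without any acid exposure of the prenyl group.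

**Step 3, Algar–Flynn–Oyamada reaction.** 6'-Methoxychalcones can divert to aurones. The fallback sets out from 6 and comes back at 8, separating ring closure from C3 oxygenation. Oxidative cyclisation with catalytic I2 in DMSO at 130 °C gives 5,7,8-trimethoxyflavone F5. Dimethyldioxirane in acetone/CH2Cl2 at 0 °C → rt epoxidises the electron-rich C2–C3 bond to give racemic 2,3-epoxy-5,7,8-trimethoxyflavanone F6. Catalytic p-TsOH in CH2Cl2 opens and tautomerises this to 8.

**Step 1, tandem acylation and regioselective mono-demethylation.** Over-demethylation or cleavage of the wrong ortho-OMe would lead to the 5,6,7-series. The fallback sets out from 1 and comes back at 3, separating C–C bond formation from ether cleavage. Directed ortho-lithiation (n-BuLi, THF, 0 °C) between two OMe groups gives 2,3,4,6-tetramethoxyphenyllithium F7. Acylation with N-methoxy-N-methylacetamide (−78 °C → rt, aq. NH4Cl) gives ketone 2, now isolated and purified. One equivalent of BCl3 in CH2Cl2 at −78 → 0 °C then effects chelation-controlled cleavage of the flanked 2-OMe to give 3, whose regiochemistry is confirmed by NOE before going on.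

## Further compounds

F1 | step 5 | 3,5,7,8-tetraacetoxyflavone | CC(=O)Oc1cc(OC(C)=O)c2c(=O)c(OC(C)=O)c(-c3ccccc3)oc2c1OC(C)=O
F2 | step 5 | 3,5,8-triacetoxy-7-hydroxyflavone | Oc1cc(OC(C)=O)c2c(=O)c(OC(C)=O)c(-c3ccccc3)oc2c1OC(C)=O
F3 | step 5 | 3,5,8-triacetoxy-7-(2-methylbut-3-en-2-yloxy)flavone | C=CC(C)(C)Oc1cc(OC(C)=O)c2c(=O)c(OC(C)=O)c(-c3ccccc3)oc2c1OC(C)=O
F4 | step 5 | 3,5,8-triacetoxy-7-hydroxy-6-prenylflavone | CC(C)=CCc1c(O)c(OC(C)=O)c2oc(-c3ccccc3)c(OC(C)=O)c(=O)c2c1OC(C)=O
F5 | step 3 | 5,7,8-trimethoxyflavone | COc1cc(OC)c2c(=O)cc(-c3ccccc3)oc2c1OC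
F6 | step 3 | 2,3-epoxy-5,7,8-trimethoxyflavanone (racemic) | COc1cc(OC)c2C(=O)C3OC3(c4ccccc4)Oc2c1OC
F7 | step 1 | 2,3,4,6-tetramethoxyphenyllithium | [Li]c1c(OC)cc(OC)c(OC)c1OC
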